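**Plan**
- **Cuts.** After removal of two benzyl groups, ring B is cut at C1–C2 and C5–C6. This gives a four-carbon diene (C2–C3–C4–C5) and the two alkyne carbons (C1, C6) of benzyl hex-2-ynoate.
- **Enabling feature.** In ring B, C2(OH)–C3(O-aroyl)–C4(OH)–C5(H) is an acetoacetate chain whose central carbon already bears the depside oxygen. C1(CO2H)–C6(propyl) is a hex-2-ynoate.
- **Earlier cuts.** The C3–O bond is cut at the sp3 stage (ring A carboxylate plus methyl 2-chloroacetoacetate). The ring A acid goes back to 5-propylresorcinol through one C–CHO bond and two O-alkyl bonds.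
- **Forward order.** Ring A is bought and decorated (steps 1–4), tied to the C4 chain (5), and silylated twice to the diene (6, 7). Ring B is closed on it with the ynoate from step 8 (9), and both benzyl groups are removed (10).
- **Stereochemistry.** The target has no stereogenic element. The transient centres in 9 and 15 are racemic and are erased.

Key step: step 9

Remark: the target has no stereocentre, stereoaxis or stereogenic double bond, so its constitution alone defines the single compound asked for.

**Step 1**
Reactants: 1 5-propylresorcinol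
Product: 3 2,4-dihydroxy-6-propylbenzaldehyde, via aryl iminium salt 2 (not isolated)
Conditions: POCl3 (1.5 equiv), DMF, 0 °C → rt; then ice–water
Reagents that add atoms: N,N-dimethylformamide CN(C)C=O; water O
Why: Vilsmeier–Haack formylation of a 5-alkylresorcinol goes to the ring position para to one hydroxyl and ortho to the other, beside the alkyl chain, and water then hydrolyses iminium salt 2 to the aldehyde.

**Step 2**
Reactants: 3 2,4-dihydroxy-6-propylbenzaldehyde; 4 benzyl bromide (1.05 equiv)
Product: 5 4-(benzyloxy)-2-hydroxy-6-propylbenzaldehyde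
Conditions: K2CO3 (1.0 equiv), acetone, reflux
Reagents that add atoms: none
Why: Williamson ether synthesis with one equivalent of base alkylates the 4-OH only, since the 2-OH is tied up in a hydrogen bond to the aldehyde oxygen and is the weaker acid and nucleophile.

**Step 3**
Reactants: 5 4-(benzyloxy)-2-hydroxy-6-propylbenzaldehyde
Product: 6 4-(benzyloxy)-2-methoxy-6-propylbenzaldehyde
Conditions: MeI (3 equiv), K2CO3, DMF, rt
Reagents that add atoms: iodomethane CI
Why: Williamson O-methylation of the remaining chelated phenol succeeds once a polar aprotic solvent and excess iodomethane are used, and nothing else in 5 can be alkylated.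

**Step 4**
Reactants: 6 4-(benzyloxy)-2-methoxy-6-propylbenzaldehyde
Product: 7 4-(benzyloxy)-2-methoxy-6-propylbenzoic acid
Conditions: NaClO2, NaH2PO4, 2-methylbut-2-ene, t-BuOH–THF–H2O, 0 °C → rt
Reagents that add atoms: sodium chlorite [Na+].[O-]Cl=O
Why: Pinnick oxidation takes the di-ortho-substituted aldehyde to the acid under buffered conditions that leave both ethers alone, with 2-methylbut-2-ene intercepting hypochlorous acid before it can chlorinate the electron-rich ring.

**Step 5**
Reactants: 7 4-(benzyloxy)-2-methoxy-6-propylbenzoic acid; 8 methyl 2-chloro-3-oxobutanoate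
Product: 9 1-methoxy-1,3-dioxobutan-2-yl 4-(benzyloxy)-2-methoxy-6-propylbenzoate (racemic)
Conditions: Et3N (1.0 equiv), DMF, 0 °C → rt
Reagents that add atoms: none
Why: SN2 displacement of the doubly carbonyl-activated chloride by a carboxylate is the standard entry to 2-acyloxy-3-oxo esters, and because the new bond forms at the carboxylate oxygen the crowding around the aroyl carbon plays no part; the new centre is racemic, labile and erased in step 6.

**Step 6**
Reactants: 9 1-methoxy-1,3-dioxobutan-2-yl 4-(benzyloxy)-2-methoxy-6-propylbenzoate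
Product: 10 1-methoxy-1-oxo-3-(trimethylsilyloxy)but-2-en-2-yl 4-(benzyloxy)-2-methoxy-6-propylbenzoate (E/Z mixture)
Conditions: Me3SiCl (1.5 equiv), Et3N (1.5 equiv), toluene, rt; filtration under Ar
Reagents that add atoms: chlorotrimethylsilane C[Si](C)(C)Cl
Why: O-Silylation of the readily enolised β-keto ester under amine-base (soft enolisation) conditions gives the conjugated silyl enol ether, the first stage of the established two-stage preparation of 1,3-bis(silyloxy)dienes, and either double-bond isomer serves.

**Step 7**
Reactants: 10 1-methoxy-1-oxo-3-(trimethylsilyloxy)but-2-en-2-yl 4-(benzyloxy)-2-methoxy-6-propylbenzoate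
Product: 12 1-methoxy-1,3-bis(trimethylsilyloxy)buta-1,3-dien-2-yl 4-(benzyloxy)-2-methoxy-6-propylbenzoate, via lithium dienolate 11 (not isolated)
Conditions: Me3SiCl (2 equiv) present from the start, LDA (1.1 equiv) added dropwise, THF, −78 °C → 0 °C; hexane, filtration under Ar; used crude
Reagents that add atoms: chlorotrimethylsilane C[Si](C)(C)Cl
Why: Kinetic γ-deprotonation of the vinylogous ester by LDA followed by O-silylation of the extended enolate is the second stage of that preparation; the chlorosilane already present (internal quench) captures 11 before a Chan-type O-to-C acyl shift or lateral lithiation of the propyl group can intervene, and the di-ortho-substituted aroyl carbonyl is shielded from the amide base.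

**Step 8**
Reactants: 13 hex-2-ynoic acid; 4 benzyl bromide
Product: 14 benzyl hex-2-ynoate
Conditions: K2CO3, DMF, rt
Reagents that add atoms: none
Why: Alkylation of the carboxylate with benzyl bromide (SN2 esterification) avoids acid or carbodiimide activation, and carbonate at room temperature is too weak to isomerise the ynoate to the allenoate.

**Step 9**
Reactants: 12 1-methoxy-1,3-bis(trimethylsilyloxy)buta-1,3-dien-2-yl 4-(benzyloxy)-2-methoxy-6-propylbenzoate; 14 benzyl hex-2-ynoate (3 equiv)
Product: 17 benzyl 3-{[4-(benzyloxy)-2-methoxy-6-propylbenzoyl]oxy}-2,4-dihydroxy-6-propylbenzoate, via cyclohexadiene cycloadduct 15 (not isolated), via bis(trimethylsilyl) ether 16 (not isolated)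
Conditions: o-xylene, 130 °C, slow Ar sweep; then 1 M HCl, THF, 0 °C → rt
Reagents that add atoms: none
Why: Proposed new method: three oxygen donors raise the diene HOMO and put its largest coefficient on the CH2 terminus, so a normal-demand, strongly asynchronous Diels–Alder reaction with the ynoate should form C5–C6 ahead of C1–C2 and give cyclohexa-1,4-diene 15, whose C2 mixed ketal loses methanol by 1,4-elimination with a C5 hydrogen to give arene 16, and dilute acid then frees both phenols. The closest known reaction type is the thermal benzannulation of the parent 1-methoxy-1,3-bis(silyloxy)buta-1,3-diene with alk-2-ynoates to 6-alkyl-2,4-dihydroxybenzoates; new here is the acyloxy group on the central diene carbon, which attenuates the donor power only mildly (2-acyloxybutadienes remain competent dienes) and whose bulk next to the C3 silyloxy group disfavours the s-trans rotamer. Ring B closes as a six-membered carbocycle by intermolecular [4+2] cycloaddition, which in its stepwise limit is a vinylogous Mukaiyama–Michael addition followed by 6-exo-trig attack of the allenolate carbon on the oxocarbenium carbon. The ketal carbon of 15 is the only new stereocentre, it forms as a racemate and disappears on aromatisation, so no stereocontrol is called for. The selectivity needed is regiochemical, and it is secured by the match of the nucleophilic CH2 terminus (future C5) with the electrophilic β-carbon of the ynoate that bears the propyl group (future C6), which leaves the benzyl ester on C1 beside the C2 oxygen. Excess ynoate and removal of methanol in the gas stream protect unreacted diene from protonolysis, and acidic rather than basic or fluoride desilylation keeps the aroyl group on O3.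

**Step 10**
Reactants: 17 benzyl 3-{[4-(benzyloxy)-2-methoxy-6-propylbenzoyl]oxy}-2,4-dihydroxy-6-propylbenzoate
Product: 18 2,4-dihydroxy-3-[(4-hydroxy-2-methoxy-6-propylbenzoyl)oxy]-6-propylbenzoic acid (CNP0482898.0)
Conditions: H2 (1 atm), 10% Pd/C, EtOAc, rt
Reagents that add atoms: none
Why: Catalytic hydrogenolysis cleaves the benzyl ether and the benzyl ester together under neutral conditions, which leaves the aryl ester, the methyl ether and the arenes intact and gives no opening for migration of the aroyl group to the neighbouring phenols or for decarboxylation.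

**Compound list**
1 | 5-propylresorcinol | CCCc1cc(O)cc(O)c1 | starting material
2 | (2,4-dihydroxy-6-propylbenzylidene)dimethyliminium dichlorophosphate | CCCc1cc(O)cc(O)c1C=[N+](C)C.[O-]P(=O)(Cl)Cl | intermediate
3 | 2,4-dihydroxy-6-propylbenzaldehyde | CCCc1cc(O)cc(O)c1C=O | intermediate
4 | benzyl bromide | BrCc1ccccc1 | starting material
5 | 4-(benzyloxy)-2-hydroxy-6-propylbenzaldehyde | CCCc1cc(OCc2ccccc2)cc(O)c1C=O | intermediate
6 | 4-(benzyloxy)-2-methoxy-6-propylbenzaldehyde | CCCc1cc(OCc2ccccc2)cc(OC)c1C=O | intermediate
7 | 4-(benzyloxy)-2-methoxy-6-propylbenzoic acid | CCCc1cc(OCc2ccccc2)cc(OC)c1C(=O)O | intermediate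
8 | methyl 2-chloro-3-oxobutanoate (racemic) | CC(=O)C(Cl)C(=O)OC | starting material
9 | 1-methoxy-1,3-dioxobutan-2-yl 4-(benzyloxy)-2-methoxy-6-propylbenzoate (racemic, labile centre) | CCCc1cc(OCc2ccccc2)cc(OC)c1C(=O)OC(C(C)=O)C(=O)OC | intermediate
10 | 1-methoxy-1-oxo-3-(trimethylsilyloxy)but-2-en-2-yl 4-(benzyloxy)-2-methoxy-6-propylbenzoate (E/Z mixture) | CCCc1cc(OCc2ccccc2)cc(OC)c1C(=O)OC(C(=O)OC)=C(C)O[Si](C)(C)C | intermediate
11 | lithium 2-{[4-(benzyloxy)-2-methoxy-6-propylbenzoyl]oxy}-1-methoxy-3-(trimethylsilyloxy)buta-1,3-dien-1-olate | [Li+].[O-]C(OC)=C(OC(=O)c1c(CCC)cc(OCc2ccccc2)cc1OC)C(=C)O[Si](C)(C)C | intermediate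
12 | 1-methoxy-1,3-bis(trimethylsilyloxy)buta-1,3-dien-2-yl 4-(benzyloxy)-2-methoxy-6-propylbenzoate (ketene acetal drawn 1E; the geometry has no consequence) | C=C(O[Si](C)(C)C)/C(OC(=O)c1c(CCC)cc(OCc2ccccc2)cc1OC)=C(/OC)O[Si](C)(C)C | intermediate
13 | hex-2-ynoic acid | CCCC#CC(=O)O | starting material
14 | benzyl hex-2-ynoate | CCCC#CC(=O)OCc1ccccc1 | intermediate
15 | benzyl 5-{[4-(benzyloxy)-2-methoxy-6-propylbenzoyl]oxy}-6-methoxy-2-propyl-4,6-bis(trimethylsilyloxy)cyclohexa-1,4-diene-1-carboxylate (racemic) | CCCC1=C(C(=O)OCc2ccccc2)C(OC)(O[Si](C)(C)C)C(OC(=O)c2c(CCC)cc(OCc3ccccc3)cc2OC)=C(O[Si](C)(C)C)C1 | intermediate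
16 | benzyl 3-{[4-(benzyloxy)-2-methoxy-6-propylbenzoyl]oxy}-6-propyl-2,4-bis(trimethylsilyloxy)benzoate | CCCc1cc(O[Si](C)(C)C)c(OC(=O)c2c(CCC)cc(OCc3ccccc3)cc2OC)c(O[Si](C)(C)C)c1C(=O)OCc1ccccc1 | intermediate
17 | benzyl 3-{[4-(benzyloxy)-2-methoxy-6-propylbenzoyl]oxy}-2,4-dihydroxy-6-propylbenzoate | CCCc1cc(OCc2ccccc2)cc(OC)c1C(=O)Oc1c(O)cc(CCC)c(C(=O)OCc2ccccc2)c1O | intermediate
18 | 2,4-dihydroxy-3-[(4-hydroxy-2-methoxy-6-propylbenzoyl)oxy]-6-propylbenzoic acid | CCCc1cc(O)cc(OC)c1C(=O)Oc1c(O)cc(CCC)c(C(=O)O)c1O | target

**Step count**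
Total step count: 10
Longest linear sequence: 9 (steps 1–7, 9, 10)

**Steps most likely to fail**

**Step 9.**
- **Risk.** The acyloxy group makes the diene less nucleophilic, and the twisted aroyl ring screens it. Protodesilylation, silyl shift or thermal breakdown may therefore outrun addition to an unactivated β-alkyl ynoate.
- **Scope of the fallback.** It uses known chemistry only. It sets out from 14 and 7 and comes back to the route at 18.
- **Ring B without the depside oxygen.** Ynoate 14 is heated with the unsubstituted 1-methoxy-1,3-bis(trimethylsilyloxy)buta-1,3-diene F1. This is the established form of the benzannulation, and after acid work-up it gives benzyl 2,4-dihydroxy-6-propylbenzoate F2.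
- **Oxygen at C3.** Rieche formylation (Cl2CHOMe, TiCl4, CH2Cl2) between the two hydroxyls gives benzyl 3-formyl-2,4-dihydroxy-6-propylbenzoate F3. Benzyl bromide with K2CO3 then gives benzyl 2,4-bis(benzyloxy)-3-formyl-6-propylbenzoate F4. Baeyer–Villiger oxidation with mCPBA gives benzyl 2,4-bis(benzyloxy)-3-(formyloxy)-6-propylbenzoate F5. Methanolysis (Et3N, MeOH) gives benzyl 2,4-bis(benzyloxy)-3-hydroxy-6-propylbenzoate F6.
- **Depside bond and deprotection.** Acid 7 is joined to this phenol through its mixed trifluoroacetic anhydride (TFAA, toluene). The electron-rich, di-ortho-substituted acid reacts there as its unhindered acylium ion. The product is benzyl 2,4-bis(benzyloxy)-3-{[4-(benzyloxy)-2-methoxy-6-propylbenzoyl]oxy}-6-propylbenzoate F7. Hydrogenolysis under the conditions of step 10 then gives 18.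

**Step 7.**
- **Risk.** The lithium dienolate may undergo O-to-C acyl migration of the Chan type or O-to-O acyl migration. The base may metalate the benzylic position of the ortho-propyl group. Silylation may also occur on carbon.
- **Fallback.** It avoids any metal enolate and changes the silyl group and the precursor of the cycloaddition. It sets out from 9 and comes back at 17.
- **Diene.** Double soft enolisation of 9 with TBSOTf and Et3N in CH2Cl2 gives, in one operation, the sturdier 1-methoxy-1,3-bis(tert-butyldimethylsilyloxy)buta-1,3-dien-2-yl 4-(benzyloxy)-2-methoxy-6-propylbenzoate F8.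
- **Return to the route.** Heating F8 with 14 as in step 9 gives, after loss of methanol, benzyl 3-{[4-(benzyloxy)-2-methoxy-6-propylbenzoyl]oxy}-2,4-bis(tert-butyldimethylsilyloxy)-6-propylbenzoate F9. This can be purified, and Et3N·3HF in THF then frees 17.

**Step 5.**
- **Risk.** The amine or the carboxylate may enolise the chloro keto ester, which leads to self-condensation. Retro-Claisen deacetylation of the product may also compete with substitution.
- **Fallback.** It replaces substitution by carbenoid insertion. It sets out from 7 and comes back at 9.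
- **Sequence.** Regitz diazo transfer to methyl acetoacetate (p-acetamidobenzenesulfonyl azide, Et3N, MeCN) gives methyl 2-diazo-3-oxobutanoate F10. Rh2(OAc)4-catalysed O–H insertion of F10 into acid 7 (CH2Cl2, reflux) delivers 9 without any base.

**Further compounds**
F1 | step 9 | 1-methoxy-1,3-bis(trimethylsilyloxy)buta-1,3-diene | C=C(O[Si](C)(C)C)C=C(OC)O[Si](C)(C)C
F2 | step 9 | benzyl 2,4-dihydroxy-6-propylbenzoate | CCCc1cc(O)cc(O)c1C(=O)OCc1ccccc1
F3 | step 9 | benzyl 3-formyl-2,4-dihydroxy-6-propylbenzoate | CCCc1cc(O)c(C=O)c(O)c1C(=O)OCc1ccccc1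
F4 | step 9 | benzyl 2,4-bis(benzyloxy)-3-formyl-6-propylbenzoate | CCCc1cc(OCc2ccccc2)c(C=O)c(OCc2ccccc2)c1C(=O)OCc1ccccc1
F5 | step 9 | benzyl 2,4-bis(benzyloxy)-3-(formyloxy)-6-propylbenzoate | CCCc1cc(OCc2ccccc2)c(OC=O)c(OCc2ccccc2)c1C(=O)OCc1ccccc1
F6 | step 9 | benzyl 2,4-bis(benzyloxy)-3-hydroxy-6-propylbenzoate | CCCc1cc(OCc2ccccc2)c(O)c(OCc2ccccc2)c1C(=O)OCc1ccccc1
F7 | step 9 | benzyl 2,4-bis(benzyloxy)-3-{[4-(benzyloxy)-2-methoxy-6-propylbenzoyl]oxy}-6-propylbenzoate | CCCc1cc(OCc2ccccc2)cc(OC)c1C(=O)Oc1c(OCc2ccccc2)cc(CCC)c(C(=O)OCc2ccccc2)c1OCc1ccccc1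
F8 | step 7 | 1-methoxy-1,3-bis(tert-butyldimethylsilyloxy)buta-1,3-dien-2-yl 4-(benzyloxy)-2-methoxy-6-propylbenzoate | C=C(O[Si](C)(C)C(C)(C)C)C(OC(=O)c1c(CCC)cc(OCc2ccccc2)cc1OC)=C(OC)O[Si](C)(C)C(C)(C)C
F9 | step 7 | benzyl 3-{[4-(benzyloxy)-2-methoxy-6-propylbenzoyl]oxy}-2,4-bis(tert-butyldimethylsilyloxy)-6-propylbenzoate | CCCc1cc(O[Si](C)(C)C(C)(C)C)c(OC(=O)c2c(CCC)cc(OCc3ccccc3)cc2OC)c(O[Si](C)(C)C(C)(C)C)c1C(=O)OCc1ccccc1
F10 | step 5 | methyl 2-diazo-3-oxobutanoate | CC(=O)C(=[N+]=[N-])C(=O)OC
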